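**Retrosynthetic overview**
1. Target ⇒ butenolide (ligand-controlled C=C reduction sets the lactone C4) ⇒ 3-furyl carbinol (singlet-oxygen dearomatisation of the furan; the lactone ring is made last).
2. 3-Furyl carbinol ⇒ 3-furyl ketone (reagent-controlled reduction sets the carbinol) ⇒ 3-acetylfuran + (Z)-alkenyl iodide (Pd enolate alkenylation).
3. (Z)-Alkenyl iodide ⇒ decalin-ethyl Grignard + propargyl alcohol + I2 (anti-carbomagnesiation fixes the Z-hydroxymethyl alkene).
4. cis-Decalin bromide ⇒ γ-keto ester ⇒ bicyclic enone (cis-selective conjugate methylation with enolate alkylation, then MeMgBr and acid to the tetrasubstituted alkene).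
5. Enone ⇒ 6-methoxy-1,1-dimethyltetralin by Birch dearomatisation and enantioselective β,γ→α,β isomerisation (key step). Ring order: ring A (already in the tetralone) → ring B (released from the anisole ring) → γ-lactone (from the furan).

Assumption: the SMILES is read as a cis-fused decalin (8a-CH3 and 4a-H on the same face, 4aR,8aS), so trans-decalin chiral-pool terpenoids are not used.
Assumption: for the catalyst-controlled step 12, on a new substrate, the antipode named is the one expected by analogy; the mirror-image catalyst is equally available. For step 3, also on a new substrate, the amine catalyst is defined as the one that gives 4aR (the quinidine- and quinine-derived amines are both available).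

Abbreviation: D = (4aR,8aS)-2,5,5,8a-tetramethyl-3,4,4a,5,6,7,8,8a-octahydronaphthalen-1-yl.

**Step 1**
Reactants: 1 6-methoxy-3,4-dihydronaphthalen-1(2H)-one
Product: 2 6-methoxy-1,1-dimethyl-1,2,3,4-tetrahydronaphthalene
Conditions: Me2Zn, TiCl4, CH2Cl2, −30 °C → rt
Reagents that add atoms: dimethylzinc, C[Zn]C
Why: Geminal dimethylation of the aryl ketone by Me2TiCl2 (Reetz reaction) runs through a benzylic cation stabilised by the para-methoxy group; no stereocentre is formed.

**Step 2**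
Reactants: 2 6-methoxy-1,1-dimethyl-1,2,3,4-tetrahydronaphthalene
Product: 4 5,5-dimethyl-3,4,5,6,7,8-hexahydronaphthalen-2(1H)-one, via dihydroanisole 3 (not isolated)
Conditions: Li, NH3 (l), t-BuOH, THF, −78 → −33 °C; then (CO2H)2, MeOH–H2O, rt
Reagents that add atoms: water, O
Why: Birch reduction protonates the ring at C5 and C8 (ortho and meta to OMe), and mild oxalic-acid hydrolysis of the enol ether gives the achiral β,γ-unsaturated ketone without conjugation.

**Step 3**
Reactants: 4 5,5-dimethyl-3,4,5,6,7,8-hexahydronaphthalen-2(1H)-one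
Product: 5 (4aR)-5,5-dimethyl-4,4a,5,6,7,8-hexahydronaphthalen-2(3H)-one
Conditions: 9-amino-9-deoxy-epi-quinidine or 9-amino-9-deoxy-epi-quinine (10 mol%, whichever gives 5), PhCO2H (20 mol%), toluene, 0 °C
Reagents that add atoms: none
Why: Chiral primary-amine (dienamine/iminium) catalysed enantioselective isomerisation of a Birch-derived β,γ-enone removes a C1 proton and delivers it to one face of C4a, setting 4aR, with conjugation as the driving force.

**Step 4**
Reactants: 5 (4aR)-5,5-dimethyl-4,4a,5,6,7,8-hexahydronaphthalen-2(3H)-one, 6 ethyl iodoacetate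
Product: 8 ethyl 2-[(4aR,8aS)-5,5,8a-trimethyl-2-oxodecahydronaphthalen-1-yl]acetate (C1 epimers), via lithium enolate 7 (not isolated)
Conditions: Me2CuLi, Et2O, −20 °C; then DMPU, ICH2CO2Et, −20 °C → rt
Reagents that add atoms: lithium dimethylcuprate, [Li+].C[Cu-]C
Why: Cuprate conjugate addition occurs anti to the C4a–C5 bond, so the new angular methyl is cis to the 4a-H (8aS, cis-decalin), and the regiodefined enolate is C-alkylated at C1 (conjugate addition–enolate alkylation).

**Step 5**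
Reactants: 8 ethyl 2-[(4aR,8aS)-5,5,8a-trimethyl-2-oxodecahydronaphthalen-1-yl]acetate
Product: 10 methyl 2-D-acetate, via lactone 9 (not isolated)
Conditions: MeMgBr (1.1 equiv), THF, −78 → 0 °C; then H2SO4, MeOH, 65 °C
Reagents that add atoms: methylmagnesium bromide, C[Mg]Br; methanol, CO
Why: Chemoselective Grignard addition to the ketone gives a tertiary alkoxide that lactonises, and acid-mediated E1 opening with Fischer esterification under equilibrating conditions gives the tetrasubstituted C1=C2 alkene (as in the sclareolide-to-ester conversion), erasing the C1 and C2 stereocentres.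

**Step 6**
Reactants: 10 methyl 2-D-acetate
Product: 11 2-D-ethan-1-ol
Conditions: LiAlH4, Et2O, 0 °C
Reagents that add atoms: none
Why: Hydride reduction of the ester to the primary alcohol; no stereocentre is touched.

**Step 7**
Reactants: 11 2-D-ethan-1-ol
Product: 12 (4aR,8aS)-1-(2-bromoethyl)-2,5,5,8a-tetramethyl-3,4,4a,5,6,7,8,8a-octahydronaphthalene
Conditions: CBr4, PPh3, CH2Cl2, 0 °C
Reagents that add atoms: tetrabromomethane, BrC(Br)(Br)Br
Why: Appel bromination (SN2 at the primary carbon) leaves the alkene and ring stereocentres untouched.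

**Step 8**
Reactants: 12 (4aR,8aS)-1-(2-bromoethyl)-2,5,5,8a-tetramethyl-3,4,4a,5,6,7,8,8a-octahydronaphthalene, 13 prop-2-yn-1-ol
Product: 16 (2Z)-3-iodo-2-(2-D-ethyl)prop-2-en-1-ol, via Grignard reagent 14 (not isolated), via alkenylmagnesium alkoxide 15 (not isolated)
Conditions: Mg, THF, 40 °C; added to ClMgOCH2C≡CH (from 13 + i-PrMgCl), CuI (10 mol%), THF–Et2O, 0 °C → rt; then I2, −40 → 0 °C
Reagents that add atoms: iodine, II
Why: Copper-catalysed anti-carbomagnesiation of the propargylic alkoxide puts the alkyl group on C2 and magnesium on C3 cis to the CH2O group (five-membered chelate), and iodinolysis with retention gives the Z-iodide.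

**Step 9**
Reactants: 16 (2Z)-3-iodo-2-(2-D-ethyl)prop-2-en-1-ol, 17 1-(furan-3-yl)ethan-1-one
Product: 18 (3Z)-1-(furan-3-yl)-4-(hydroxymethyl)-6-D-hex-3-en-1-one
Conditions: LiHMDS (3.2 equiv), Pd2(dba)3 (2.5 mol%), 2-dicyclohexylphosphino-2',4',6'-triisopropylbiphenyl (10 mol%), THF–toluene, 0 → 45 °C; AcOH, −78 °C
Reagents that add atoms: none
Why: Palladium-catalysed α-alkenylation of the methyl ketone enolate proceeds with retention of alkene geometry, and the product stays as its enolate until kinetic protonation at low temperature gives the β,γ-unsaturated ketone.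

**Step 10**
Reactants: 18 (3Z)-1-(furan-3-yl)-4-(hydroxymethyl)-6-D-hex-3-en-1-one
Product: 19 (2Z,5R)-5-(furan-3-yl)-2-(2-D-ethyl)pent-2-ene-1,5-diol
Conditions: (S)-2-methyl-CBS-oxazaborolidine (20 mol%), catecholborane, toluene, −78 °C; MeOH
Reagents that add atoms: none
Why: Corey–Bakshi–Shibata reduction with furyl as the large group and CH2 as the small group gives the R carbinol, by analogy with acetophenone giving (R)-1-phenylethanol with the (S)-catalyst.

**Step 11**
Reactants: 19 (2Z,5R)-5-(furan-3-yl)-2-(2-D-ethyl)pent-2-ene-1,5-diol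
Product: 22 4-[(1R,3Z)-1-hydroxy-4-(hydroxymethyl)-6-D-hex-3-en-1-yl]furan-2(5H)-one, via furan endoperoxide 20 (not isolated), via hydroxybutenolide 21 (not isolated)
Conditions: O2, hν, rose bengal (cat.), i-Pr2NEt, CH2Cl2, −78 °C; then NaBH4, EtOH, 0 °C; 1 M HCl to pH 3
Reagents that add atoms: dioxygen, O=O
Why: [4+2] addition of singlet oxygen dearomatises the furan faster than the hindered alkenes react, the hindered base removes the less hindered C5–H of the endoperoxide to give the 4-substituted 5-hydroxybutenolide, and borohydride reduction of its masked aldehyde followed by relactonisation gives the β-substituted butenolide.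

**Step 12**
Reactants: 22 4-[(1R,3Z)-1-hydroxy-4-(hydroxymethyl)-6-D-hex-3-en-1-yl]furan-2(5H)-one
Product: 23 (4S)-4-[(1R,3Z)-1-hydroxy-4-(hydroxymethyl)-6-D-hex-3-en-1-yl]oxolan-2-one (target)
Conditions: Cu(OAc)2·H2O (3 mol%), (R)-DTBM-SEGPHOS (3 mol%), (EtO)2MeSiH, t-BuOH, toluene, 0 °C → rt; aq. NH4F
Reagents that add atoms: none
Why: Ligand-controlled copper hydride 1,4-reduction (asymmetric conjugate reduction) adds hydride to the Re face of C4, setting 4S, and leaves the isolated tri- and tetrasubstituted alkenes untouched.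

**Compound list**
1 | 6-methoxy-3,4-dihydronaphthalen-1(2H)-one | COc1ccc2C(=O)CCCc2c1 | starting material
2 | 6-methoxy-1,1-dimethyl-1,2,3,4-tetrahydronaphthalene | COc1ccc2c(c1)CCCC2(C)C | intermediate
3 | 6-methoxy-1,1-dimethyl-1,2,3,4,5,8-hexahydronaphthalene | COC1=CCC2=C(C1)CCCC2(C)C | intermediate
4 | 5,5-dimethyl-3,4,5,6,7,8-hexahydronaphthalen-2(1H)-one | O=C1CCC2=C(C1)CCCC2(C)C | intermediate
5 | (4aR)-5,5-dimethyl-4,4a,5,6,7,8-hexahydronaphthalen-2(3H)-one | O=C1C=C2CCCC(C)(C)[C@H]2CC1 | intermediate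
6 | ethyl iodoacetate | CCOC(=O)CI | starting material
7 | lithium (4aR,8aS)-5,5,8a-trimethyl-3,4,4a,5,6,7,8,8a-octahydronaphthalen-2-olate | [Li]OC1=C[C@@]2(C)CCCC(C)(C)[C@H]2CC1 | intermediate
8 | ethyl 2-[(4aR,8aS)-5,5,8a-trimethyl-2-oxodecahydronaphthalen-1-yl]acetate (C1 epimers) | O=C1C(CC(=O)OCC)[C@@]2(C)CCCC(C)(C)[C@H]2CC1 | intermediate
9 | (5aR,9aS)-3a,6,6,9a-tetramethyldecahydronaphtho[2,1-b]furan-2(1H)-one (C3a/C9b epimers) | O=C1CC2[C@@]3(C)CCCC(C)(C)[C@H]3CCC2(C)O1 | intermediate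
10 | methyl 2-[(4aR,8aS)-2,5,5,8a-tetramethyl-3,4,4a,5,6,7,8,8a-octahydronaphthalen-1-yl]acetate | CC1=C(CC(=O)OC)[C@@]2(C)CCCC(C)(C)[C@H]2CC1 | intermediate
11 | 2-[(4aR,8aS)-2,5,5,8a-tetramethyl-3,4,4a,5,6,7,8,8a-octahydronaphthalen-1-yl]ethan-1-ol | CC1=C(CCO)[C@@]2(C)CCCC(C)(C)[C@H]2CC1 | intermediate
12 | (4aR,8aS)-1-(2-bromoethyl)-2,5,5,8a-tetramethyl-3,4,4a,5,6,7,8,8a-octahydronaphthalene | CC1=C(CCBr)[C@@]2(C)CCCC(C)(C)[C@H]2CC1 | intermediate
13 | prop-2-yn-1-ol | OCC#C | starting material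
14 | (2-D-ethyl)magnesium bromide | CC1=C(CC[Mg]Br)[C@@]2(C)CCCC(C)(C)[C@H]2CC1 | intermediate
15 | chloromagnesium (2Z)-3-(bromomagnesio)-2-(2-D-ethyl)prop-2-en-1-olate | CC1=C(CC/C(=C/[Mg]Br)CO[Mg]Cl)[C@@]2(C)CCCC(C)(C)[C@H]2CC1 | intermediate
16 | (2Z)-3-iodo-2-(2-D-ethyl)prop-2-en-1-ol | CC1=C(CC/C(=C/I)CO)[C@@]2(C)CCCC(C)(C)[C@H]2CC1 | intermediate
17 | 1-(furan-3-yl)ethan-1-one | CC(=O)c1ccoc1 | starting material
18 | (3Z)-1-(furan-3-yl)-4-(hydroxymethyl)-6-D-hex-3-en-1-one | CC1=C(CC/C(=C/CC(=O)c3ccoc3)CO)[C@@]2(C)CCCC(C)(C)[C@H]2CC1 | intermediate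
19 | (2Z,5R)-5-(furan-3-yl)-2-(2-D-ethyl)pent-2-ene-1,5-diol | CC1=C(CC/C(=C/C[C@@H](O)c3ccoc3)CO)[C@@]2(C)CCCC(C)(C)[C@H]2CC1 | intermediate
20 | 2,3,7-trioxabicyclo[2.2.1]hept-5-ene endoperoxide of 19 (5-substituted) | CC1=C(CC/C(=C/C[C@@H](O)C3=CC4OOC3O4)CO)[C@@]2(C)CCCC(C)(C)[C@H]2CC1 | intermediate
21 | 5-hydroxy-4-[(1R,3Z)-1-hydroxy-4-(hydroxymethyl)-6-D-hex-3-en-1-yl]furan-2(5H)-one (C5 epimers) | CC1=C(CC/C(=C/C[C@@H](O)C3=CC(=O)OC3O)CO)[C@@]2(C)CCCC(C)(C)[C@H]2CC1 | intermediate
22 | 4-[(1R,3Z)-1-hydroxy-4-(hydroxymethyl)-6-D-hex-3-en-1-yl]furan-2(5H)-one | CC1=C(CC/C(=C/C[C@@H](O)C3=CC(=O)OC3)CO)[C@@]2(C)CCCC(C)(C)[C@H]2CC1 | intermediate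
23 | (4S)-4-[(1R,3Z)-1-hydroxy-4-(hydroxymethyl)-6-[(4aR,8aS)-2,5,5,8a-tetramethyl-3,4,4a,5,6,7,8,8a-octahydronaphthalen-1-yl]hex-3-en-1-yl]oxolan-2-one | CC1=C(CC/C(=C/C[C@@H](O)[C@@H]2COC(=O)C2)CO)[C@@]2(C)CCCC(C)(C)[C@H]2CC1 | target

**Total step count:** 12. **Longest linear sequence:** 12 (from 1; compounds 6, 13 and 17 are bought).

**Steps most likely to fail**

Step 3. A ring-fused β,γ-enone with a tetrasubstituted alkene lies outside the usual substrate range of the amine-catalysed isomerisation, so rate and ee may be low. The fallback sets out from 4 and comes back at 5. Isomerise 4 with HCl in MeOH to the racemate, that is 5 plus its enantiomer (4aS)-5,5-dimethyl-4,4a,5,6,7,8-hexahydronaphthalen-2(3H)-one F1. Add lithiated (S)-N,S-dimethyl-S-phenylsulfoximine F2 (from the sulfoximine and n-BuLi, THF, −78 °C) to the carbonyl. Separate on silica the diastereomeric β-hydroxysulfoximines, the adduct of 5 F3 and the adduct of the enantiomer F4. Heat F3 in toluene at 110 °C, which returns 5 by retro-addition. The same adducts can upgrade partly enriched 5.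

Step 9. The hindered Z-iodide carries a free alkoxide, so conversion may be low, and the β,γ-alkene may migrate into conjugation. The fallback sets out from 16 and comes back at 18. Negishi coupling of 16 with commercial (2-ethoxy-2-oxoethyl)zinc bromide (Pd(PPh3)4, THF, 50 °C) gives ethyl (3Z)-4-(hydroxymethyl)-6-D-hex-3-enoate F5. This closes onto the cis-CH2OH (PPTS, benzene, 60 °C) to give 5-(2-D-ethyl)-3,6-dihydro-2H-pyran-2-one F6. Furan-3-yllithium F7 (from 3-bromofuran and n-BuLi, THF, −78 °C) adds once to the lactone carbonyl, and work-up opens the lactol to ketone 18.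

Step 12. C4 is set by the ligand next to an existing carbinol, so a mismatched pair or alkoxide-directed delivery could erode the diastereomer ratio; the C4 epimers are diastereomers and separable, but yield would suffer. The fallback sets out from 22 and comes back at 23. Silylate both hydroxyls (TBSOTf, 2,6-lutidine, CH2Cl2) to the bis-TBS ether of 22 F8. Hydrogenate the butenolide C=C with H2 (100 atm) and Ru(OAc)2(BINAP) (antipode giving 4S; MeOH–CH2Cl2, 50 °C) to the bis-TBS ether of 23 F9. This carbonyl-directed hydrogenation leaves unfunctionalised tri- and tetrasubstituted alkenes alone once no free OH is left to direct it. Remove the silyl groups with HF·pyridine in THF.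

**Further compounds**
F1 | step 3 | (4aS)-5,5-dimethyl-4,4a,5,6,7,8-hexahydronaphthalen-2(3H)-one | O=C1C=C2CCCC(C)(C)[C@@H]2CC1
F2 | step 3 | lithiated (S)-N,S-dimethyl-S-phenylsulfoximine | [Li]C[S@@](=O)(=NC)c1ccccc1
F3 | step 3 | β-hydroxysulfoximine adduct of 5 (carbinol epimers) | OC1(C[S@@](=O)(=NC)c3ccccc3)C=C2CCCC(C)(C)[C@H]2CC1
F4 | step 3 | β-hydroxysulfoximine adduct of F1 (carbinol epimers) | OC1(C[S@@](=O)(=NC)c3ccccc3)C=C2CCCC(C)(C)[C@@H]2CC1
F5 | step 9 | ethyl (3Z)-4-(hydroxymethyl)-6-D-hex-3-enoate | CC1=C(CC/C(=C/CC(=O)OCC)CO)[C@@]2(C)CCCC(C)(C)[C@H]2CC1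
F6 | step 9 | 5-(2-D-ethyl)-3,6-dihydro-2H-pyran-2-one | CC1=C(CCC3=CCC(=O)OC3)[C@@]2(C)CCCC(C)(C)[C@H]2CC1
F7 | step 9 | furan-3-yllithium | [Li]c1ccoc1
F8 | step 12 | bis-TBS ether of 22 | CC1=C(CC/C(=C/C[C@@H](O[Si](C)(C)C(C)(C)C)C3=CC(=O)OC3)CO[Si](C)(C)C(C)(C)C)[C@@]2(C)CCCC(C)(C)[C@H]2CC1
F9 | step 12 | bis-TBS ether of 23 | CC1=C(CC/C(=C/C[C@@H](O[Si](C)(C)C(C)(C)C)[C@@H]3COC(=O)C3)CO[Si](C)(C)C(C)(C)C)[C@@]2(C)CCCC(C)(C)[C@H]2CC1
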